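**Plan**

- The side chain is numbered C1' (benzylic) to C17'. The enabling feature is the C11' carbinol, flanked by C12' of the hexyl tail and by the C10' methylene on alkene carbon C9'. The only ring is the resorcinol benzene, bought intact, so no ring is formed.
- Retrosynthesis: C11'–OH goes back to C11'–B. Then C11'–C12' and C9'–C10' are cut together, giving a hexyl anion, a vinylboron unit (C10'–C11') and a Z-alkenyl bromide. Then C8'=C9' (dibromomethylenation of the C8' aldehyde) and aryl–C1' (Sonogashira) are cut.
- Forward: bis-MOM 5-bromoresorcinol and oct-7-yn-1-ol give the saturated C8 alcohol, then the aldehyde, the gem-dibromoalkene and the Z-bromide (C1'–C9'). The three-component coupling adds C10'–C17'. C–B oxidation and MOM removal finish the route.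
- Stereochemistry: C11' (S) is set by the chiral palladium–bisphosphine catalyst during the 1,2-boronate shift and passes to oxygen with retention. The Z alkene comes from hydrogenolysis of the trans C–Br bond of the dibromoalkene and is kept through oxidative addition and reductive elimination.

Key step: step 7

Assumption: the (Sp,Sp) enantiomer of the Mandyphos ligand is taken to give the (S)-boronate; if the sense of induction is the opposite for this alkyl/Z-alkenyl pairing, the (Rp,Rp) ligand is used in an otherwise unchanged step.

**Route**

Step 1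
Reactants: 1 5-bromobenzene-1,3-diol
Product: 2 1-bromo-3,5-bis(methoxymethoxy)benzene
Conditions: MOMCl, i-Pr2NEt, CH2Cl2, 0 °C → rt
Reagents that add atoms: chloromethyl methyl ether, COCCl
Why: Base-mediated O-alkylation of both phenols should give the bis-acetal ether, which is inert to the amine, hydride, organometallic and alkaline peroxide conditions that follow.

Step 2
Reactants: 2 1-bromo-3,5-bis(methoxymethoxy)benzene; 3 oct-7-yn-1-ol
Product: 4 8-[3,5-bis(methoxymethoxy)phenyl]oct-7-yn-1-ol
Conditions: PdCl2(PPh3)2 (cat.), CuI (cat.), Et3N, DMF, 70 °C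
Reagents that add atoms: none
Why: Sonogashira coupling of the aryl bromide with the terminal alkyne should form the aryl–C1' bond, and the free primary alcohol and the MOM ethers are tolerated.

Step 3
Reactants: 4 8-[3,5-bis(methoxymethoxy)phenyl]oct-7-yn-1-ol
Product: 5 8-[3,5-bis(methoxymethoxy)phenyl]octan-1-ol
Conditions: H2 (1 atm), Pd/C, EtOAc, rt
Reagents that add atoms: none
Why: Catalytic hydrogenation should saturate the aryl alkyne fully; there is no benzylic C–O bond to hydrogenolyse and aryl MOM ethers are stable under neutral hydrogenation.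

Step 4
Reactants: 5 8-[3,5-bis(methoxymethoxy)phenyl]octan-1-ol
Product: 6 8-[3,5-bis(methoxymethoxy)phenyl]octanal
Conditions: TEMPO (cat.), PhI(OAc)2, CH2Cl2, rt
Reagents that add atoms: none
Why: Oxoammonium-mediated oxidation (TEMPO/hypervalent iodine) should stop at the aldehyde under anhydrous conditions, and the acetic acid released is too weak to touch the MOM ethers.

Step 5
Reactants: 6 8-[3,5-bis(methoxymethoxy)phenyl]octanal
Product: 7 1-(9,9-dibromonon-8-en-1-yl)-3,5-bis(methoxymethoxy)benzene
Conditions: CBr4, PPh3, Et3N, CH2Cl2, 0 °C
Reagents that add atoms: carbon tetrabromide, BrC(Br)(Br)Br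
Why: Corey–Fuchs dibromomethylenation (Wittig reaction of Ph3P=CBr2 made in the flask) should add C9' to the aldehyde; the amine buffer protects the acetal ethers and the reagent does not brominate the electron-rich ring.

Step 6
Reactants: 7 1-(9,9-dibromonon-8-en-1-yl)-3,5-bis(methoxymethoxy)benzene
Product: 8 1-[(Z)-9-bromonon-8-en-1-yl]-3,5-bis(methoxymethoxy)benzene
Conditions: Bu3SnH, Pd(PPh3)4 (cat.), toluene, rt; aq. KF work-up
Reagents that add atoms: none
Why: In this palladium-catalysed tin hydride hydrogenolysis of a 1,1-dibromoalkene, Pd(0) should insert selectively into the less hindered C–Br bond trans to the chain and replace it by hydrogen, leaving bromine cis to the chain (Z).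

Step 7
Reactants: 9 n-hexyllithium; 10 4,4,5,5-tetramethyl-2-vinyl-1,3,2-dioxaborolane (vinylboronic acid pinacol ester); 8 1-[(Z)-9-bromonon-8-en-1-yl]-3,5-bis(methoxymethoxy)benzene
Product: 12 2-{(7S,9Z)-17-[3,5-bis(methoxymethoxy)phenyl]heptadec-9-en-7-yl}-4,4,5,5-tetramethyl-1,3,2-dioxaborolane, via lithium hexyl(vinyl)pinacolatoborate 11 (not isolated)
Conditions: 9 (1.0 equiv) + 10, Et2O, 0 °C → rt; solvent exchange; then 8, Pd(OAc)2 (cat.), (Sp,Sp)-Mandyphos (cat.), NaOTf, THF, 60 °C
Reagents that add atoms: none
Why: The four-coordinate boronate 11 is formed first so that no free alkyllithium meets 8; Pd(0)–bisphosphine adds to the C–Br bond of 8 with retention of the Z geometry, and once bromide is removed as NaBr the cationic alkenylpalladium binds the vinyl group of 11 and triggers a 1,2-metallate shift in which hexyl moves from boron to the α-carbon (C11'–C12') anti to palladium while Pd–C10' forms, after which reductive elimination makes C9'–C10'. The closest known reaction type is the enantioselective palladium-catalysed conjunctive cross-coupling of vinylboron ate complexes with C(sp2) triflates and halides, used here with an alkyl migrating group and a Z-alkenyl bromide. No ring is closed. The one new stereocentre, C11', is controlled by the chiral ferrocenyl bisphosphine, which fixes the alkene face bound to palladium during the stereospecific anti migration. The step needs the metallate shift to outrun direct Suzuki-type transmetalation and β-hydride elimination, and needs reductive elimination to be faster than alkenylpalladium isomerisation; the poorly transmetalating four-coordinate pinacol boronate, the wide-bite-angle ligand and the triflate salt that keeps palladium cationic and halide-free should secure this.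

Step 8
Reactants: 12 2-{(7S,9Z)-17-[3,5-bis(methoxymethoxy)phenyl]heptadec-9-en-7-yl}-4,4,5,5-tetramethyl-1,3,2-dioxaborolane
Product: 13 (7S,9Z)-17-[3,5-bis(methoxymethoxy)phenyl]heptadec-9-en-7-ol
Conditions: NaOH (aq.), H2O2 (aq.), THF, 0 °C → rt
Reagents that add atoms: hydrogen peroxide, OO
Why: Hydroperoxide adds to boron and the secondary alkyl group migrates from boron to oxygen with retention (boronate oxidation), so the (S) configuration is carried over; the isolated Z alkene and the MOM ethers are inert to alkaline peroxide.

Step 9
Reactants: 13 (7S,9Z)-17-[3,5-bis(methoxymethoxy)phenyl]heptadec-9-en-7-ol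
Product: 14 5-[(8Z,11S)-11-hydroxyheptadec-8-en-1-yl]benzene-1,3-diol (CNP0134805.1)
Conditions: HCl (cat.), MeOH, 40 °C
Reagents that add atoms: none
Why: Acid-catalysed acetal exchange in methanol should free both phenols, with the methoxymethyl unit trapped as dimethoxymethane; the carbinol stereocentre and the remote Z alkene are not involved under dilute acid.

**Compound list**

1 | 5-bromobenzene-1,3-diol | Oc1cc(O)cc(Br)c1 | starting material
2 | 1-bromo-3,5-bis(methoxymethoxy)benzene | COCOc1cc(Br)cc(OCOC)c1 | intermediate
3 | oct-7-yn-1-ol | C#CCCCCCCO | starting material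
4 | 8-[3,5-bis(methoxymethoxy)phenyl]oct-7-yn-1-ol | OCCCCCCC#Cc1cc(OCOC)cc(OCOC)c1 | intermediate
5 | 8-[3,5-bis(methoxymethoxy)phenyl]octan-1-ol | OCCCCCCCCc1cc(OCOC)cc(OCOC)c1 | intermediate
6 | 8-[3,5-bis(methoxymethoxy)phenyl]octanal | O=CCCCCCCCc1cc(OCOC)cc(OCOC)c1 | intermediate
7 | 1-(9,9-dibromonon-8-en-1-yl)-3,5-bis(methoxymethoxy)benzene | BrC(Br)=CCCCCCCCc1cc(OCOC)cc(OCOC)c1 | intermediate
8 | 1-[(Z)-9-bromonon-8-en-1-yl]-3,5-bis(methoxymethoxy)benzene | Br/C=C\CCCCCCCc1cc(OCOC)cc(OCOC)c1 | intermediate
9 | n-hexyllithium | [Li]CCCCCC | starting material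
10 | 4,4,5,5-tetramethyl-2-vinyl-1,3,2-dioxaborolane | C=CB1OC(C)(C)C(C)(C)O1 | starting material
11 | lithium hexyl(vinyl)pinacolatoborate (formed in the flask, not isolated) | [Li+].CCCCCC[B-]1(C=C)OC(C)(C)C(C)(C)O1 | intermediate
12 | 2-{(7S,9Z)-17-[3,5-bis(methoxymethoxy)phenyl]heptadec-9-en-7-yl}-4,4,5,5-tetramethyl-1,3,2-dioxaborolane | CCCCCC[C@H](B1OC(C)(C)C(C)(C)O1)C/C=C\CCCCCCCc1cc(OCOC)cc(OCOC)c1 | intermediate
13 | (7S,9Z)-17-[3,5-bis(methoxymethoxy)phenyl]heptadec-9-en-7-ol | CCCCCC[C@H](O)C/C=C\CCCCCCCc1cc(OCOC)cc(OCOC)c1 | intermediate
14 | 5-[(8Z,11S)-11-hydroxyheptadec-8-en-1-yl]benzene-1,3-diol | CCCCCC[C@H](O)C/C=C\CCCCCCCc1cc(O)cc(O)c1 | target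

**Totals**

Total step count: 9. Longest linear sequence: 9 steps (1 to 14); 3, 9 and 10 are bought and enter in steps 2 and 7.

**Steps most likely to fail**

Step 7. The coupling may go wrong in several ways: direct transfer of vinyl or hexyl to palladium instead of the metallate shift, β-hydride elimination from the alkylpalladium intermediate, partial loss of Z geometry by alkenylpalladium isomerisation, weak facial discrimination with the cis-substituted electrophile, or halide inhibition of the catalyst. The fallback builds the carbinol by a different disconnection, with C10'–C11' taken from a chiral epoxide and C9'–C10' made by acetylide opening. It sets out from aldehyde 6. Ohira–Bestmann homologation (dimethyl (1-diazo-2-oxopropyl)phosphonate, K2CO3, MeOH) should give 1-(non-8-yn-1-yl)-3,5-bis(methoxymethoxy)benzene F1. Deprotonation with n-BuLi in THF at −78 °C gives {9-[3,5-bis(methoxymethoxy)phenyl]non-1-yn-1-yl}lithium F2. With BF3·OEt2 this should open commercial (S)-2-hexyloxirane (CCCCCC[C@H]1CO1) at its terminal carbon, leaving the epoxide stereocentre untouched, to give (7S)-17-[3,5-bis(methoxymethoxy)phenyl]heptadec-9-yn-7-ol F3. Lindlar semi-hydrogenation (H2, Pd/CaCO3/Pb, quinoline, EtOAc) should then give the Z alkene, and the fallback comes back to the route at 13.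

Step 6. The hydrogenolysis may over-reduce to the terminal alkene, may discriminate incompletely between the two C–Br bonds, or may leave tin residues that poison the palladium catalyst of step 7. The fallback avoids tin and sets the geometry by syn hydrogen delivery to an alkyne. It sets out from 7. Dehydrobromination with NaHMDS (1 equiv, THF, −100 °C) should give 1-(9-bromonon-8-yn-1-yl)-3,5-bis(methoxymethoxy)benzene F4. Diimide reduction (2-nitrobenzenesulfonyl hydrazide, Et3N, THF/i-PrOH, rt) should add hydrogen syn across the triple bond, and the fallback comes back to the route at 8.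

Step 9. Under acid, the released formaldehyde equivalent may be captured by the homoallylic alcohol and alkene in a Prins-type closure, or may substitute the unveiled, electron-rich resorcinol ring. The fallback reverses the order of unmasking so that no free carbinol is present during the acid step. It sets out from 12. HCl (cat.) in MeOH should remove the MOM groups while the pinacol boronate survives, giving 5-[(8Z,11S)-11-(4,4,5,5-tetramethyl-1,3,2-dioxaborolan-2-yl)heptadec-8-en-1-yl]benzene-1,3-diol F5. Mild oxidation with sodium perborate (NaBO3·4H2O, THF/H2O, rt) should then convert C–B to C–OH with retention, and the fallback comes back to the route at 14.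

**Further compounds**

F1 | step 7 | 1-(non-8-yn-1-yl)-3,5-bis(methoxymethoxy)benzene | C#CCCCCCCCc1cc(OCOC)cc(OCOC)c1
F2 | step 7 | {9-[3,5-bis(methoxymethoxy)phenyl]non-1-yn-1-yl}lithium | [Li]C#CCCCCCCCc1cc(OCOC)cc(OCOC)c1
F3 | step 7 | (7S)-17-[3,5-bis(methoxymethoxy)phenyl]heptadec-9-yn-7-ol | CCCCCC[C@H](O)CC#CCCCCCCCc1cc(OCOC)cc(OCOC)c1
F4 | step 6 | 1-(9-bromonon-8-yn-1-yl)-3,5-bis(methoxymethoxy)benzene | BrC#CCCCCCCCc1cc(OCOC)cc(OCOC)c1
F5 | step 9 | 5-[(8Z,11S)-11-(4,4,5,5-tetramethyl-1,3,2-dioxaborolan-2-yl)heptadec-8-en-1-yl]benzene-1,3-diol | CCCCCC[C@H](B1OC(C)(C)C(C)(C)O1)C/C=C\CCCCCCCc1cc(O)cc(O)c1
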